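Numbering is that of labdane: C4 carries C19 (CH3, β) and C18 (CO2H, α), C5/C10 are the ring fusion, C8 carries OAc and C17, C9 carries the chain C11–C13.
Retrosynthetic cuts, in order: acetate and benzyl esters; C11=C12 (Wittig); C5–C10 and C3–C4 together (intramolecular Diels–Alder); C1–C2 (Pd coupling); C10–C20 (carboalumination); C9–C10 (acetylide opening of an epoxide); geraniol remains.
Enabling feature: ring A (C1–C5, C10) is unsubstituted at C1–C3 and C4 bears a carbonyl carbon (C18), so ring A is the cyclohexene of a C10=C1–C2=C3 diene and a C4=C5 enal; C6–C9 of ring B is the tether and already holds the C8/C9 stereodiad.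
Forward: geraniol (C4–C9, C11, C17–C19) is epoxidised, the chain is grown at C9 to the diene, C18 is oxidised to the enal, rings B and A close together in step 9, then the C11–C13 chain and the acetate are added.
Stereochemistry: C8 from Sharpless epoxidation (D-(−)-tartrate); C9 by SN2 inversion at the epoxide; C10 and C5 from the silylene-locked chair of the tether; C4 from the E geometry of the enal, which goes back to the E-methyl group of geraniol.
Key step: step 9

Remark: 1, 4, 10, 19 and all reagents are taken as commercial; α/β follow the labdane convention (β = face of the C10 methyl); the C8/C11 diol is bridged as a di-tert-butylsilylene because this bridge, unlike a ketal, is inert to Me3Al and Me2AlCl.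

Step 1
Reactants: 1 geraniol
Product: 2 (2R,3R)-2,3-epoxygeraniol
Conditions: Ti(OiPr)4 (5 mol%), D-(−)-diethyl tartrate (7.5 mol%), t-BuOOH, 4 Å MS, CH2Cl2, −20 °C
Reagents that add atoms: tert-butyl hydroperoxide, CC(C)(C)OO
Why: Katsuki–Sharpless asymmetric epoxidation acts only on the allylic C2=C3 alkene, and the D-(−)-tartrate catalyst delivers oxygen to the face that gives the (2R,3R)-epoxide, which fixes the future C8 as R.

Step 2
Reactants: 2 (2R,3R)-2,3-epoxygeraniol
Product: 3 (2R,3R)-2,3-epoxygeranyl tert-butyldimethylsilyl ether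
Conditions: TBSCl, imidazole, CH2Cl2, 0 °C → rt
Reagents that add atoms: tert-butyldimethylsilyl chloride, CC(C)(C)[Si](C)(C)Cl
Why: Routine silylation of the primary alcohol removes the acidic proton and the Payne rearrangement pathway before the carbanion step and leaves the epoxide untouched.

Step 3
Reactants: 3 (2R,3R)-2,3-epoxygeranyl tert-butyldimethylsilyl ether; 4 ethynyltrimethylsilane
Product: 6 (2S,3R)-1-(tert-butyldimethylsilyloxy)-3,7-dimethyl-2-[(trimethylsilyl)ethynyl]oct-6-en-3-ol, via lithium (trimethylsilyl)acetylide 5 (not isolated)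
Conditions: 4, n-BuLi, THF, −78 °C; BF3·OEt2; then 3, −78 °C
Reagents that add atoms: ethynyltrimethylsilane (4), C#C[Si](C)(C)C
Why: In this Yamaguchi–Hirao alkynylation the BF3-activated trisubstituted epoxide should be opened by the acetylide in SN2 fashion at the secondary carbon (future C9) and not at the fully substituted one, so C9 is set by inversion while the tertiary C8–O bond stays intact, which gives the anti (2S,3R) stereodiad.

Step 4
Reactants: 6 (2S,3R)-1-(tert-butyldimethylsilyloxy)-3,7-dimethyl-2-[(trimethylsilyl)ethynyl]oct-6-en-3-ol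
Product: 7 (2S,3R)-2-ethynyl-3,7-dimethyloct-6-ene-1,3-diol
Conditions: TBAF, THF, 0 °C → rt
Reagents that add atoms: none
Why: Fluoride cleaves the O–Si bond of the primary silyl ether and the C(sp)–Si bond of the alkynylsilane in one operation without touching either stereocentre.

Step 5
Reactants: 7 (2S,3R)-2-ethynyl-3,7-dimethyloct-6-ene-1,3-diol
Product: 8 (4R,5S)-2,2-di-tert-butyl-5-ethynyl-4-methyl-4-(4-methylpent-3-en-1-yl)-1,3,2-dioxasilinane
Conditions: t-Bu2Si(OTf)2, 2,6-lutidine, CH2Cl2, 0 °C → rt
Reagents that add atoms: di-tert-butylsilyl bis(trifluoromethanesulfonate), CC(C)(C)[Si](OS(=O)(=O)C(F)(F)F)(OS(=O)(=O)C(F)(F)F)C(C)(C)C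
Why: The bis(triflate) silylates even tertiary alcohols, so the 1,3-diol should close to the six-membered silylene that later holds O8 and C11 gauche and survives the aluminium reagents and the selenium oxidation.

Step 6
Reactants: 8 (4R,5S)-2,2-di-tert-butyl-5-ethynyl-4-methyl-4-(4-methylpent-3-en-1-yl)-1,3,2-dioxasilinane
Product: 9 (2E)-5-[(4R,5S)-2,2-di-tert-butyl-5-ethynyl-4-methyl-1,3,2-dioxasilinan-4-yl]-2-methylpent-2-en-1-ol
Conditions: SeO2 (cat.), t-BuOOH, salicylic acid (cat.), CH2Cl2, rt
Reagents that add atoms: selenium dioxide (catalytic oxygen carrier), O=[Se]=O; tert-butyl hydroperoxide (terminal oxidant), CC(C)(C)OO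
Why: The SeO2/t-BuOOH allylic oxidation (ene reaction then [2,3]-sigmatropic shift) selects the E-methyl group of a 2-methylalk-2-ene terminus, so the carbon that becomes C18 is hydroxylated with the E geometry kept, while the hindered propargylic C–H should react far more slowly.

Step 7
Reactants: 9 (2E)-5-[(4R,5S)-2,2-di-tert-butyl-5-ethynyl-4-methyl-1,3,2-dioxasilinan-4-yl]-2-methylpent-2-en-1-ol; 10 vinyl bromide
Product: 12 (2E)-5-{(4R,5S)-2,2-di-tert-butyl-4-methyl-5-[(2E)-penta-2,4-dien-2-yl]-1,3,2-dioxasilinan-4-yl}-2-methylpent-2-en-1-ol, via alkenyldimethylalane 11 (not isolated)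
Conditions: Me3Al (3 equiv), Cp2ZrCl2 (0.3 equiv), CH2Cl2, 0 °C → rt; then 10, Pd(PPh3)4 (5 mol%), ZnCl2 (cat.), THF, rt
Reagents that add atoms: trimethylaluminium, C[Al](C)C; vinyl bromide (10), C=CBr
Why: Negishi zirconium-catalysed carboalumination adds CH3 and Al syn across the terminal alkyne with the methyl (C20) on the internal carbon, and palladium-catalysed coupling of the alkenylalane with vinyl bromide goes with retention, so the diene should form with C9 trans to the vinyl group while the free hydroxyl rides along as its aluminium alkoxide.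

Step 8
Reactants: 12 (2E)-5-{(4R,5S)-2,2-di-tert-butyl-4-methyl-5-[(2E)-penta-2,4-dien-2-yl]-1,3,2-dioxasilinan-4-yl}-2-methylpent-2-en-1-ol
Product: 13 (2E)-5-{(4R,5S)-2,2-di-tert-butyl-4-methyl-5-[(2E)-penta-2,4-dien-2-yl]-1,3,2-dioxasilinan-4-yl}-2-methylpent-2-enal
Conditions: MnO2, CH2Cl2, rt
Reagents that add atoms: none
Why: Activated manganese dioxide oxidises the allylic alcohol to the enal without touching the diene or the silylene and without E/Z isomerisation.

Step 9
Reactants: 13 (2E)-5-{(4R,5S)-2,2-di-tert-butyl-4-methyl-5-[(2E)-penta-2,4-dien-2-yl]-1,3,2-dioxasilinan-4-yl}-2-methylpent-2-enal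
Product: 14 8α,11-(di-tert-butylsilylenedioxy)-12,13,14,15,16-pentanorlabd-1-en-18-al
Conditions: Me2AlCl (1.2 equiv), CH2Cl2 (0.01 M), −78 → −20 °C
Reagents that add atoms: none
Why: Me2AlCl binds the formyl oxygen and the (E)-2-methylenal C4=C5 adds across the C10=C1–C2=C3 diene in a concerted but asynchronous [4+2] cycloaddition in which the C5–C10 bond leads and the C3–C4 bond follows, the closest known type being the Lewis-acid-promoted type 1 intramolecular Diels–Alder reaction of (2E,8E)-2,8,10-trienals to trans-fused octalins. Ring B closes by the C5–C10 bond through the four-atom C6–C9 tether in a chair, and ring A is closed by the C3–C4 bond as the new cyclohexene (C1=C2) of the cycloaddition itself. C10 and C5 are controlled by the silylene, which can only bridge O8 and C11 when both are equatorial on the forming chair, so the diene is met on the face that puts the C10 methyl axial and β and H5 axial and α. C4 is controlled by the retained E geometry of the enal, which places the formyl carbon cis to H5 (α, equatorial, the future C18) and the C4 methyl β and axial. The selectivity needed is endo-formyl with the tether exo, since only this transition state gives the trans ring fusion; the Lewis-acid-complexed formyl group and the preference of terminally activated 1,7,9-decatrienes for the anti transition state should secure it against the syn-axial contact of the C4 and C10 methyl groups that this transition state has to carry. The low temperature also keeps the diene, which has a methyl cis to the vinyl group, from 1,5-hydrogen shift.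

Step 10
Reactants: 14 8α,11-(di-tert-butylsilylenedioxy)-12,13,14,15,16-pentanorlabd-1-en-18-al
Product: 15 8α,11-(di-tert-butylsilylenedioxy)-12,13,14,15,16-pentanorlabd-1-en-18-oic acid
Conditions: NaClO2, NaH2PO4, 2-methyl-2-butene, t-BuOH/H2O, rt
Reagents that add atoms: sodium chlorite, [Na+].[O-]Cl=O
Why: Pinnick chlorite oxidation converts even an aldehyde on a quaternary carbon into the acid, and 2-methyl-2-butene intercepts the hypochlorous acid before it can add to the C1=C2 alkene.

Step 11
Reactants: 15 8α,11-(di-tert-butylsilylenedioxy)-12,13,14,15,16-pentanorlabd-1-en-18-oic acid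
Product: 16 benzyl 8α,11-(di-tert-butylsilylenedioxy)-12,13,14,15,16-pentanorlabd-1-en-18-oate
Conditions: BnBr, K2CO3, DMF, rt
Reagents that add atoms: benzyl bromide, BrCc1ccccc1
Why: O-Alkylation of the carboxylate is an SN2 reaction at the benzylic carbon, so crowding at C4 does not matter, and the ester is one that the final hydrogenation removes.

Step 12
Reactants: 16 benzyl 8α,11-(di-tert-butylsilylenedioxy)-12,13,14,15,16-pentanorlabd-1-en-18-oate
Product: 17 benzyl 8α,11-dihydroxy-12,13,14,15,16-pentanorlabd-1-en-18-oate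
Conditions: HF·pyridine, THF, 0 °C → rt
Reagents that add atoms: none
Why: Fluoride-driven cleavage of both Si–O bonds frees the tertiary C8 and primary C11 alcohols under conditions that leave the benzyl ester and the alkene alone.

Step 13
Reactants: 17 benzyl 8α,11-dihydroxy-12,13,14,15,16-pentanorlabd-1-en-18-oate
Product: 18 benzyl 8α-hydroxy-11-oxo-12,13,14,15,16-pentanorlabd-1-en-18-oate
Conditions: Dess–Martin periodinane, CH2Cl2, 0 °C → rt
Reagents that add atoms: none
Why: Dess–Martin oxidation takes the primary alcohol to the aldehyde under near-neutral conditions in which the tertiary alcohol cannot react and the equatorial formyl group at C9 has no reason to epimerise.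

Step 14
Reactants: 18 benzyl 8α-hydroxy-11-oxo-12,13,14,15,16-pentanorlabd-1-en-18-oate; 19 benzyl (triphenylphosphoranylidene)acetate
Product: 20 dibenzyl (11E)-8α-hydroxy-14,15,16-trinorlabda-1,11-diene-13,18-dioate
Conditions: 19 (2 equiv), toluene, 90 °C
Reagents that add atoms: benzyl (triphenylphosphoranylidene)acetate (19), O=C(OCc1ccccc1)C=P(c1ccccc1)(c1ccccc1)c1ccccc1
Why: Wittig olefination with a stabilised, non-basic ylide adds C12 and C13 as the (E)-enoate without exposing the β-hydroxy aldehyde to base, at the price of prolonged heating for this hindered aldehyde.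

Step 15
Reactants: 20 dibenzyl (11E)-8α-hydroxy-14,15,16-trinorlabda-1,11-diene-13,18-dioate
Product: 21 dibenzyl (11E)-8α-acetoxy-14,15,16-trinorlabda-1,11-diene-13,18-dioate
Conditions: AcCl, N,N-dimethylaniline, CH2Cl2, rt
Reagents that add atoms: acetyl chloride, CC(=O)Cl
Why: Acetyl chloride with N,N-dimethylaniline is an established way to acylate hindered tertiary terpene alcohols without ionising them, so the equatorial 8α-hydroxyl should become the acetate with C8 unchanged.

Step 16
Reactants: 21 dibenzyl (11E)-8α-acetoxy-14,15,16-trinorlabda-1,11-diene-13,18-dioate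
Product: 22 8α-acetoxy-14,15,16-trinorlabdane-13,18-dioic acid
Conditions: H2 (1 atm), 10% Pd/C, EtOAc, rt
Reagents that add atoms: none
Why: Hydrogenation over palladium saturates the C11=C12 and C1=C2 alkenes, neither of which creates a stereocentre, and hydrogenolyses both benzyl esters, while the tertiary acetate, which is neither allylic nor benzylic, is kept.

Compound list
1 | geraniol | CC(C)=CCC/C(C)=C/CO | starting material
2 | (2R,3R)-2,3-epoxygeraniol, [(2R,3R)-3-methyl-3-(4-methylpent-3-en-1-yl)oxiran-2-yl]methanol | CC(C)=CCC[C@@]1(C)O[C@@H]1CO | intermediate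
3 | (2R,3R)-2,3-epoxygeranyl tert-butyldimethylsilyl ether | CC(C)=CCC[C@@]1(C)O[C@@H]1CO[Si](C)(C)C(C)(C)C | intermediate
4 | ethynyltrimethylsilane | C#C[Si](C)(C)C | starting material
5 | lithium (trimethylsilyl)acetylide (formed in the flask, not isolated) | [Li]C#C[Si](C)(C)C | intermediate
6 | (2S,3R)-1-(tert-butyldimethylsilyloxy)-3,7-dimethyl-2-[(trimethylsilyl)ethynyl]oct-6-en-3-ol | CC(C)=CCC[C@@](C)(O)[C@H](CO[Si](C)(C)C(C)(C)C)C#C[Si](C)(C)C | intermediate
7 | (2S,3R)-2-ethynyl-3,7-dimethyloct-6-ene-1,3-diol | CC(C)=CCC[C@@](C)(O)[C@H](CO)C#C | intermediate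
8 | (4R,5S)-2,2-di-tert-butyl-5-ethynyl-4-methyl-4-(4-methylpent-3-en-1-yl)-1,3,2-dioxasilinane | CC(C)=CCC[C@@]1(C)O[Si](C(C)(C)C)(C(C)(C)C)OC[C@@H]1C#C | intermediate
9 | (2E)-5-[(4R,5S)-2,2-di-tert-butyl-5-ethynyl-4-methyl-1,3,2-dioxasilinan-4-yl]-2-methylpent-2-en-1-ol | OC/C(C)=C/CC[C@@]1(C)O[Si](C(C)(C)C)(C(C)(C)C)OC[C@@H]1C#C | intermediate
10 | vinyl bromide | C=CBr | starting material
11 | (E)-alkenyldimethylalane from 9, with the hydroxyl as its dimethylaluminium alkoxide (formed in the flask, not isolated) | C[Al](C)OC/C(C)=C/CC[C@@]1(C)O[Si](C(C)(C)C)(C(C)(C)C)OC[C@@H]1/C(C)=C/[Al](C)C | intermediate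
12 | (2E)-5-{(4R,5S)-2,2-di-tert-butyl-4-methyl-5-[(2E)-penta-2,4-dien-2-yl]-1,3,2-dioxasilinan-4-yl}-2-methylpent-2-en-1-ol | OC/C(C)=C/CC[C@@]1(C)O[Si](C(C)(C)C)(C(C)(C)C)OC[C@@H]1/C(C)=C/C=C | intermediate
13 | (2E)-5-{(4R,5S)-2,2-di-tert-butyl-4-methyl-5-[(2E)-penta-2,4-dien-2-yl]-1,3,2-dioxasilinan-4-yl}-2-methylpent-2-enal | O=C/C(C)=C/CC[C@@]1(C)O[Si](C(C)(C)C)(C(C)(C)C)OC[C@@H]1/C(C)=C/C=C | intermediate
14 | 8α,11-(di-tert-butylsilylenedioxy)-12,13,14,15,16-pentanorlabd-1-en-18-al (4R,5R,8R,9S,10S; trans-decalin, 4α-CHO, 4β-CH3, 8β-CH3, 10β-CH3) | CC(C)(C)[Si]3(C(C)(C)C)O[C@]1(C)CC[C@@H]2[C@](C)(C=CC[C@@]2(C)C=O)[C@H]1CO3 | intermediate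
15 | 8α,11-(di-tert-butylsilylenedioxy)-12,13,14,15,16-pentanorlabd-1-en-18-oic acid | CC(C)(C)[Si]3(C(C)(C)C)O[C@]1(C)CC[C@@H]2[C@](C)(C=CC[C@@]2(C)C(=O)O)[C@H]1CO3 | intermediate
16 | benzyl 8α,11-(di-tert-butylsilylenedioxy)-12,13,14,15,16-pentanorlabd-1-en-18-oate | CC(C)(C)[Si]3(C(C)(C)C)O[C@]1(C)CC[C@@H]2[C@](C)(C=CC[C@@]2(C)C(=O)OCc4ccccc4)[C@H]1CO3 | intermediate
17 | benzyl 8α,11-dihydroxy-12,13,14,15,16-pentanorlabd-1-en-18-oate | O[C@]1(C)CC[C@@H]2[C@](C)(C=CC[C@@]2(C)C(=O)OCc3ccccc3)[C@H]1CO | intermediate
18 | benzyl 8α-hydroxy-11-oxo-12,13,14,15,16-pentanorlabd-1-en-18-oate | O[C@]1(C)CC[C@@H]2[C@](C)(C=CC[C@@]2(C)C(=O)OCc3ccccc3)[C@H]1C=O | intermediate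
19 | benzyl (triphenylphosphoranylidene)acetate | O=C(OCc1ccccc1)C=P(c1ccccc1)(c1ccccc1)c1ccccc1 | starting material
20 | dibenzyl (11E)-8α-hydroxy-14,15,16-trinorlabda-1,11-diene-13,18-dioate | O[C@]1(C)CC[C@@H]2[C@](C)(C=CC[C@@]2(C)C(=O)OCc3ccccc3)[C@H]1/C=C/C(=O)OCc4ccccc4 | intermediate
21 | dibenzyl (11E)-8α-acetoxy-14,15,16-trinorlabda-1,11-diene-13,18-dioate | CC(=O)O[C@]1(C)CC[C@@H]2[C@](C)(C=CC[C@@]2(C)C(=O)OCc3ccccc3)[C@H]1/C=C/C(=O)OCc4ccccc4 | intermediate
22 | 8α-acetoxy-14,15,16-trinorlabdane-13,18-dioic acid (4R,5R,8R,9R,10S) | CC(=O)O[C@]1(C)CC[C@@H]2[C@](C)(CCC[C@@]2(C)C(=O)O)[C@H]1CCC(=O)O | target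

Total step count: 16. Longest linear sequence: 16 steps (1 to 22); 4, 10 and 19 enter as bought compounds.

Steps most likely to fail

Step 9. The cycloaddition may be slow because the diene terminus C10 is doubly substituted. Endo selectivity, and with it the trans ring fusion, may be eroded by the syn-axial contact between the C4 and C10 methyl groups, so that cis-fused material forms. Warming to force the reaction would invite 1,5-hydrogen shift in the diene. The fallback sets out from 13 and returns at 14, and replaces the neutral enal by an alkoxyallyl cation as dienophile (ionic Diels–Alder reaction). 13 is treated with 1,2-bis(trimethylsilyloxy)ethane and catalytic TMSOTf in CH2Cl2 at −78 °C to give the trienal ethylene acetal F1. The same acid, or catalytic TfOH, at −78 → −40 °C ionises F1 to the 1,3-dioxolan-2-ylium-substituted allyl cation, whose earlier and more asynchronous transition state should be less sensitive to the methyl–methyl contact, and gives the cycloadduct ethylene acetal F2. Hydrolysis with PPTS in aqueous acetone returns aldehyde 14.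

Step 3. The acetylide may attack the tertiary epoxide carbon, or the Lewis acid may trigger ionisation and hydride shift of the epoxide before the C–C bond forms. The fallback sets out from 2 and returns at 7, and uses a Lewis-acid-free SN2 displacement on a base-stable ether. 2 is alkylated (NaH, 4-methoxybenzyl chloride, Bu4NI, THF/DMF, 0 °C) to the epoxygeranyl 4-methoxybenzyl ether F3. Lithium acetylide–ethylenediamine complex in DMSO at rt to 40 °C can only reach the secondary carbon and should give the ethynyl alcohol 4-methoxybenzyl ether F4 with the same inversion. DDQ in CH2Cl2/pH 7 buffer removes the benzyl ether and delivers diol 7.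

Step 14. Olefination of the aldehyde, which is flanked by two fully substituted carbons, may be sluggish, and the prolonged heating may lead to retro-aldol cleavage or dehydration of the β-hydroxy aldehyde. The fallback sets out from 18 and returns at 20, and uses a masked hydroxyl and a more nucleophilic phosphonate carbanion. 18 is silylated with 1-(trimethylsilyl)imidazole in CH2Cl2 to the 8-O-trimethylsilyl aldehyde F5. Horner–Wadsworth–Emmons reaction with benzyl diethylphosphonoacetate and NaH in THF at 0 °C → rt should give the 8-O-trimethylsilyl dienoate F6. Brief treatment with HF·pyridine in THF at 0 °C removes the silyl group to give 20.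

Further compounds
F1 | step 9 | 2-[(2E)-5-{(4R,5S)-2,2-di-tert-butyl-4-methyl-5-[(2E)-penta-2,4-dien-2-yl]-1,3,2-dioxasilinan-4-yl}pent-2-en-2-yl]-1,3-dioxolane (ethylene acetal of 13) | C1COC(O1)/C(C)=C/CC[C@@]2(C)O[Si](C(C)(C)C)(C(C)(C)C)OC[C@@H]2/C(C)=C/C=C
F2 | step 9 | ethylene acetal of 14, 8α,11-(di-tert-butylsilylenedioxy)-18,18-(ethylenedioxy)-12,13,14,15,16-pentanorlabd-1-ene | CC(C)(C)[Si]3(C(C)(C)C)O[C@]1(C)CC[C@@H]2[C@](C)(C=CC[C@@]2(C)C4OCCO4)[C@H]1CO3
F3 | step 3 | (2R,3R)-2,3-epoxygeranyl 4-methoxybenzyl ether | CC(C)=CCC[C@@]1(C)O[C@@H]1COCc2ccc(OC)cc2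
F4 | step 3 | (2S,3R)-2-ethynyl-1-[(4-methoxybenzyl)oxy]-3,7-dimethyloct-6-en-3-ol | CC(C)=CCC[C@@](C)(O)[C@H](COCc1ccc(OC)cc1)C#C
F5 | step 14 | benzyl 11-oxo-8α-(trimethylsilyloxy)-12,13,14,15,16-pentanorlabd-1-en-18-oate | C[Si](C)(C)O[C@]1(C)CC[C@@H]2[C@](C)(C=CC[C@@]2(C)C(=O)OCc3ccccc3)[C@H]1C=O
F6 | step 14 | dibenzyl (11E)-8α-(trimethylsilyloxy)-14,15,16-trinorlabda-1,11-diene-13,18-dioate | C[Si](C)(C)O[C@]1(C)CC[C@@H]2[C@](C)(C=CC[C@@]2(C)C(=O)OCc3ccccc3)[C@H]1/C=C/C(=O)OCc4ccccc4
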